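**Plan** (carotenoid numbering: ring C1–C6, chain C7–C15, primed numbers for the identical second half)
1. The retrosynthesis cuts the central C15–C15' single bond of the C2-symmetric retro-dodecaene into two identical C20 halves, then in each half the ring–chain bond C6–C7 and the chain bond C11=C12.
2. Enabling feature: in each half C15 is tied through the conjugated path C14=C13 … C6=C5 to the C4 methylene of the cyclohexene ring. A C15 carbinol on a normal retinoid (ring C5=C6, C4H2) is therefore the latent form of the retro array C14=C15 … C4=C5, and the target is the twofold vinylogous (1,12) dehydration product of the 15,15'-pinacol of a (3R)-3-silyloxyretinal.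
3. Forward: the ring enters as enol triflate 3 from (4R,6R)-actinol 1; the chain C7–C15 as tetraenylstannane 8 from enynol 4 and C5 phosphonate 7 (Horner–Wadsworth–Emmons, C11=C12); Stille coupling makes C6–C7; the ester is taken to aldehyde 11.
4. Two molecules of 11 are joined at their electrophilic C15 carbons by titanium ketyl homocoupling; the bis-sulfonate of the diol loses both oxygens with a shift of all ten double bonds; fluoride frees the two hydroxyls.
5. Stereochemistry: C3/C3' come unchanged from C4 of 1 (3R in the β-ring series becomes 3S in the retro ring by a change of CIP priority only). Chain geometry comes from syn-hydrostannylation, E-selective olefination and the all-trans cation of the elimination (6E as in anhydroretinol); the C15/C15' carbinol centres are transient.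

Key step: step 9

Remark: (4R,6R)-actinol 1, enynol 4 and phosphonate 7 are taken as catalogue compounds; 7 is sold as an E/Z mixture, which converges because its anion is a delocalised allyl anion.

**Step 1**
Reactants: 1 (4R,6R)-4-hydroxy-2,2,6-trimethylcyclohexan-1-one
Product: 2 (4R,6R)-4-[(tert-butyldimethylsilyl)oxy]-2,2,6-trimethylcyclohexan-1-one
Conditions: TBSCl, imidazole, DMF, rt
Reagents that add atoms: tert-butyldimethylsilyl chloride, CC(C)(C)[Si](C)(C)Cl
Why: Standard silylation of a secondary alcohol, which leaves the carbinol centre (the future C3) untouched.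

**Step 2**
Reactants: 2 (4R,6R)-4-[(tert-butyldimethylsilyl)oxy]-2,2,6-trimethylcyclohexan-1-one
Product: 3 (4R)-4-[(tert-butyldimethylsilyl)oxy]-2,6,6-trimethylcyclohex-1-en-1-yl trifluoromethanesulfonate
Conditions: LiN(i-Pr)2, THF, −78 °C; then PhNTf2, −78 °C → rt
Reagents that add atoms: N-phenylbis(trifluoromethanesulfonimide), O=S(=O)(N(c1ccccc1)S(=O)(=O)C(F)(F)F)C(F)(F)F
Why: Only C6 of the ketone carries an α-hydrogen (C2 is quaternary), so enolate O-triflation should give the tetrasubstituted enol triflate regiospecifically; the methyl-bearing centre is erased as intended, and the silyloxy group is γ to the carbonyl and cannot β-eliminate.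

**Step 3**
Reactants: 4 (2E)-3-methylpent-2-en-4-yn-1-ol
Product: 5 (2E,4E)-3-methyl-5-(tributylstannyl)penta-2,4-dien-1-ol
Conditions: Bu3SnH, PdCl2(PPh3)2 (2 mol %), THF, 0 °C → rt
Reagents that add atoms: tributyltin hydride, CCCC[SnH](CCCC)CCCC
Why: Palladium-catalysed hydrostannylation of a terminal, alkene-conjugated alkyne is a syn addition that places tin on the terminal carbon and should give the 4E dienylstannane, the minor internal regioisomer being removed by chromatography.

**Step 4**
Reactants: 5 (2E,4E)-3-methyl-5-(tributylstannyl)penta-2,4-dien-1-ol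
Product: 6 (2E,4E)-3-methyl-5-(tributylstannyl)penta-2,4-dienal
Conditions: MnO2, CH2Cl2, rt
Reagents that add atoms: none
Why: Activated MnO2 oxidises allylic alcohols under neutral conditions, which should keep the vinyl–tin bond and both double-bond geometries.

**Step 5**
Reactants: 6 (2E,4E)-3-methyl-5-(tributylstannyl)penta-2,4-dienal; 7 triethyl 3-methyl-4-phosphonocrotonate
Product: 8 ethyl (2E,4E,6E,8E)-3,7-dimethyl-9-(tributylstannyl)nona-2,4,6,8-tetraenoate
Conditions: 7, n-BuLi, THF–DMPU, 0 °C; then 6, −78 → 0 °C
Reagents that add atoms: none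
Why: Horner–Wadsworth–Emmons olefination of the lithiated phosphonocrotonate, which reacts at the carbon next to phosphorus, should form the new disubstituted double bond (future C11=C12) E and deliver the 2E ester predominantly.

**Step 6**
Reactants: 3 (4R)-4-[(tert-butyldimethylsilyl)oxy]-2,6,6-trimethylcyclohex-1-en-1-yl trifluoromethanesulfonate; 8 ethyl (2E,4E,6E,8E)-3,7-dimethyl-9-(tributylstannyl)nona-2,4,6,8-tetraenoate
Product: 9 ethyl (3R)-3-[(tert-butyldimethylsilyl)oxy]retinoate (all-E)
Conditions: Pd2(dba)3 (5 mol %), AsPh3 (40 mol %), NMP, 60 °C, dark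
Reagents that add atoms: none
Why: Stille coupling with the weakly bound arsine ligand in a polar solvent is the established way to join hindered 2,6,6-trimethylcyclohexenyl triflates to alkenylstannanes, and transmetalation proceeds with retention of the stannane geometry (C6–C7 bond).

**Step 7**
Reactants: 9 ethyl (3R)-3-[(tert-butyldimethylsilyl)oxy]retinoate
Product: 10 (3R)-3-[(tert-butyldimethylsilyl)oxy]retinol (all-E)
Conditions: i-Bu2AlH (2.5 equiv), CH2Cl2, −78 °C; aq KNaC4H4O6 work-up
Reagents that add atoms: none
Why: i-Bu2AlH reduces the conjugated ester by 1,2-addition to the allylic alcohol and leaves the silyl ether and the polyene alone.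

**Step 8**
Reactants: 10 (3R)-3-[(tert-butyldimethylsilyl)oxy]retinol
Product: 11 (3R)-3-[(tert-butyldimethylsilyl)oxy]retinal (all-E)
Conditions: MnO2, CH2Cl2, rt, dark
Reagents that add atoms: none
Why: MnO2 oxidation of the pentaenylic primary alcohol is the standard retinol-to-retinal conversion and should not disturb the all-E chain.

**Step 9**
Reactants: 11 (3R)-3-[(tert-butyldimethylsilyl)oxy]retinal (two molecules)
Product: 12 (3R,3'R)-3,3'-bis[(tert-butyldimethylsilyl)oxy]-15,15'-dihydro-β,β-carotene-15,15'-diol (mixture of dl and meso forms at C15/C15')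
Conditions: Cp2TiCl2 (2.2 equiv), Mn dust, THF, rt (green Cp2TiCl); then 11, rt, dark, argon; aq NaHCO3 work-up
Reagents that add atoms: none
Why: Cp2TiCl (trivalent titanium) binds the aldehyde oxygen and transfers one electron, and two titanium-bound ketyl radicals, whose spin is delocalised from C15 to C5, combine at C15 to give the pinacolate of tetravalent titanium, which is hydrolysed on work-up. The closest known reaction type is the Cp2TiCl-mediated pinacol coupling of α,β-unsaturated and aromatic aldehydes, and the low-valent titanium dimerisation of retinal to β-carotene passes through the same C15–C15' pinacolate. No ring is closed. The new stereocentres C15 and C15' should form as a dl/meso mixture (the titanium-bridged transition state favours dl), which is of no consequence because both carbons become trigonal again in step 10. The step needs 1,2-coupling at C15 instead of coupling through C13, C11 or C9, and it must stop before deoxygenation or reduction to 10; the O–Ti bond that keeps the reaction at the carbinyl carbon, the methyl groups on C13 and C9, and the inability of Cp2TiCl to deoxygenate a pinacolate at rt should secure this, while the silyl ethers and the polyene are inert to this mild reductant. The event joins two carbons of like (electrophilic) polarity, builds the whole C40 skeleton from one C20 aldehyde, and leaves on each C15 the hydroxyl that the retro shift needs as leaving group.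

**Step 10**
Reactants: 12 (3R,3'R)-3,3'-bis[(tert-butyldimethylsilyl)oxy]-15,15'-dihydro-β,β-carotene-15,15'-diol
Product: 14 (3S,3'S)-3,3'-bis[(tert-butyldimethylsilyl)oxy]-4',5'-didehydro-4,5'-retro-β,β-carotene (all-E), via 15,15'-bis(methanesulfonate) 13 (not isolated)
Conditions: Ms2O (3 equiv), i-Pr2NEt (8 equiv), CH2Cl2, −40 °C; then 0 °C → rt, dark, argon
Reagents that add atoms: none
Why: Both carbinols are sulfonylated in the cold before either leaves, each pentaenylic mesylate then ionises on warming to a cation delocalised from C15 to C5, and the hindered amine removes a proton from the ring methylene C4 (vinylogous E1, the retinol-to-anhydroretinol dehydration done twice); no free hydroxyl stands beside the cation, so a pinacol-type shift is excluded, the basic medium spares the C3 silyl ethers that become allylic, and the 6E geometry should follow as in anhydroretinol because C8 avoids the in-plane C5 methyl.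

**Step 11**
Reactants: 14 (3S,3'S)-3,3'-bis[(tert-butyldimethylsilyl)oxy]-4',5'-didehydro-4,5'-retro-β,β-carotene
Product: 15 (3S,3'S)-4',5'-didehydro-4,5'-retro-β,β-carotene-3,3'-diol (all-E; the target)
Conditions: Bu4NF, THF, 0 °C → rt, dark, argon
Reagents that add atoms: none
Why: Fluoride cleaves the two secondary silyl ethers without acid, so the allylic C3 carbinols next to the dodecaene are not ionised and their configuration is kept.

**Compound list**
1 | (4R,6R)-4-hydroxy-2,2,6-trimethylcyclohexan-1-one (actinol) | O=C1C(C)(C)C[C@H](O)C[C@H]1C | starting material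
2 | (4R,6R)-4-[(tert-butyldimethylsilyl)oxy]-2,2,6-trimethylcyclohexan-1-one | O=C1C(C)(C)C[C@H](O[Si](C)(C)C(C)(C)C)C[C@H]1C | intermediate
3 | (4R)-4-[(tert-butyldimethylsilyl)oxy]-2,6,6-trimethylcyclohex-1-en-1-yl trifluoromethanesulfonate | CC1=C(OS(=O)(=O)C(F)(F)F)C(C)(C)C[C@H](O[Si](C)(C)C(C)(C)C)C1 | intermediate
4 | (2E)-3-methylpent-2-en-4-yn-1-ol | C#C/C(C)=C/CO | starting material
5 | (2E,4E)-3-methyl-5-(tributylstannyl)penta-2,4-dien-1-ol | CCCC[Sn](CCCC)(CCCC)/C=C/C(C)=C/CO | intermediate
6 | (2E,4E)-3-methyl-5-(tributylstannyl)penta-2,4-dienal | CCCC[Sn](CCCC)(CCCC)/C=C/C(C)=C/C=O | intermediate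
7 | triethyl 3-methyl-4-phosphonocrotonate (drawn as the E isomer) | CCOC(=O)/C=C(\C)CP(=O)(OCC)OCC | starting material
8 | ethyl (2E,4E,6E,8E)-3,7-dimethyl-9-(tributylstannyl)nona-2,4,6,8-tetraenoate | CCCC[Sn](CCCC)(CCCC)/C=C/C(C)=C/C=C/C(C)=C/C(=O)OCC | intermediate
9 | ethyl (3R)-3-[(tert-butyldimethylsilyl)oxy]retinoate (all-E) | CC1=C(/C=C/C(C)=C/C=C/C(C)=C/C(=O)OCC)C(C)(C)C[C@H](O[Si](C)(C)C(C)(C)C)C1 | intermediate
10 | (3R)-3-[(tert-butyldimethylsilyl)oxy]retinol (all-E) | CC1=C(/C=C/C(C)=C/C=C/C(C)=C/CO)C(C)(C)C[C@H](O[Si](C)(C)C(C)(C)C)C1 | intermediate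
11 | (3R)-3-[(tert-butyldimethylsilyl)oxy]retinal (all-E) | CC1=C(/C=C/C(C)=C/C=C/C(C)=C/C=O)C(C)(C)C[C@H](O[Si](C)(C)C(C)(C)C)C1 | intermediate
12 | (3R,3'R)-3,3'-bis[(tert-butyldimethylsilyl)oxy]-15,15'-dihydro-β,β-carotene-15,15'-diol (dl/meso mixture at C15/C15') | CC1=C(/C=C/C(C)=C/C=C/C(C)=C/C(O)C(O)/C=C(C)/C=C/C=C(C)/C=C/C2=C(C)C[C@@H](O[Si](C)(C)C(C)(C)C)CC2(C)C)C(C)(C)C[C@H](O[Si](C)(C)C(C)(C)C)C1 | intermediate
13 | 15,15'-bis(methanesulfonate) of 12 (not isolated) | CC1=C(/C=C/C(C)=C/C=C/C(C)=C/C(OS(C)(=O)=O)C(OS(C)(=O)=O)/C=C(C)/C=C/C=C(C)/C=C/C2=C(C)C[C@@H](O[Si](C)(C)C(C)(C)C)CC2(C)C)C(C)(C)C[C@H](O[Si](C)(C)C(C)(C)C)C1 | intermediate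
14 | (3S,3'S)-3,3'-bis[(tert-butyldimethylsilyl)oxy]-4',5'-didehydro-4,5'-retro-β,β-carotene (all-E) | CC1=C[C@@H](O[Si](C)(C)C(C)(C)C)CC(C)(C)\C1=C/C=C(C)/C=C/C=C(C)/C=C/C=C/C(C)=C/C=C/C(C)=C/C=C1/C(C)=C[C@@H](O[Si](C)(C)C(C)(C)C)CC1(C)C | intermediate
15 | (3S,3'S)-4',5'-didehydro-4,5'-retro-β,β-carotene-3,3'-diol (all-E) | CC1=C[C@@H](O)CC(C)(C)\C1=C/C=C(C)/C=C/C=C(C)/C=C/C=C/C(C)=C/C=C/C(C)=C/C=C1/C(C)=C[C@@H](O)CC1(C)C | target

**Count**
Total steps: 11. Longest linear sequence: 9 steps (4 → 5 → 6 → 8 → 9 → 10 → 11 → 12 → 14 → 15).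

**Steps most likely to fail**

Step 9. The delocalised ketyl may couple through a vinylogous carbon, the pinacolate may revert, or reduction may run on to the alcohol. The fallback sets out from 11 and joins the same two C15 carbons as a double bond: McMurry coupling (TiCl3, LiAlH4, THF, reflux, as for retinal to β-carotene) should give the bis-silyl ether of zeaxanthin, (3R,3'R)-3,3'-bis[(tert-butyldimethylsilyl)oxy]-β,β-carotene F1. N-Bromosuccinimide in ethanol-free CHCl3 at low temperature, followed by N-ethylmorpholine, then brominates C4 and eliminates HBr through the polyene (ionisation at C4, proton loss from C4'); this is the known retro-dehydrogenation of carotenes and zeaxanthin esters. The fallback returns to the route at 14.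

Step 10. Ionisation may be diverted: capture of the cation by a neighbouring oxygen or by the base, proton loss from the C5 methyl instead of C4, incomplete second elimination or poor control of the C6=C7 geometry. The fallback sets out from 12 and removes the two oxygens reductively instead of by ionisation. 1,1'-Thiocarbonyldiimidazole (toluene, 60 °C) should give the cyclic thionocarbonate of the 15,15'-diol F2. Corey–Winter olefination with 1,3-dimethyl-2-phenyl-1,3,2-diazaphospholidine at 40 °C gives the zeaxanthin bis-silyl ether, the compound F1 of the fallback for step 9; a 15Z portion from the meso diol does not matter, because C15–C15' ends as a single bond. The N-bromosuccinimide dehydrogenation described there returns to the route at 14.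

Step 6. Oxidative addition at the tetrasubstituted, doubly flanked triflate may be slow, leaving time for stannane homocoupling, protodestannylation and E/Z scrambling of the tetraene. The fallback sets out from 3 and builds the chain stepwise from a small alkyne. Sonogashira coupling with 4 (PdCl2(PPh3)2, CuI, i-Pr2NH, DMF) should give (2E)-5-[(4R)-4-[(tert-butyldimethylsilyl)oxy]-2,6,6-trimethylcyclohex-1-en-1-yl]-3-methylpent-2-en-4-yn-1-ol F3. Hydroxyl-directed hydroalumination with LiAlH4 in THF reduces the triple bond to the E alkene and gives (2E,4E)-5-[(4R)-4-[(tert-butyldimethylsilyl)oxy]-2,6,6-trimethylcyclohex-1-en-1-yl]-3-methylpenta-2,4-dien-1-ol F4. MnO2 gives the corresponding dienal F5, and Horner–Wadsworth–Emmons olefination with 7 (n-BuLi, THF–DMPU) returns to the route at 9.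

**Further compounds**
F1 | step 9 | (3R,3'R)-3,3'-bis[(tert-butyldimethylsilyl)oxy]-β,β-carotene (all-E) | CC1=C(/C=C/C(C)=C/C=C/C(C)=C/C=C/C=C(C)/C=C/C=C(C)/C=C/C2=C(C)C[C@@H](O[Si](C)(C)C(C)(C)C)CC2(C)C)C(C)(C)C[C@H](O[Si](C)(C)C(C)(C)C)C1
F2 | step 10 | cyclic thionocarbonate (1,3-dioxolane-2-thione) of diol 12 | CC1=C(/C=C/C(C)=C/C=C/C(C)=C/C2OC(=S)OC2/C=C(C)/C=C/C=C(C)/C=C/C3=C(C)C[C@@H](O[Si](C)(C)C(C)(C)C)CC3(C)C)C(C)(C)C[C@H](O[Si](C)(C)C(C)(C)C)C1
F3 | step 6 | (2E)-5-[(4R)-4-[(tert-butyldimethylsilyl)oxy]-2,6,6-trimethylcyclohex-1-en-1-yl]-3-methylpent-2-en-4-yn-1-ol | CC1=C(C#C/C(C)=C/CO)C(C)(C)C[C@H](O[Si](C)(C)C(C)(C)C)C1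
F4 | step 6 | (2E,4E)-5-[(4R)-4-[(tert-butyldimethylsilyl)oxy]-2,6,6-trimethylcyclohex-1-en-1-yl]-3-methylpenta-2,4-dien-1-ol | CC1=C(/C=C/C(C)=C/CO)C(C)(C)C[C@H](O[Si](C)(C)C(C)(C)C)C1
F5 | step 6 | (2E,4E)-5-[(4R)-4-[(tert-butyldimethylsilyl)oxy]-2,6,6-trimethylcyclohex-1-en-1-yl]-3-methylpenta-2,4-dienal | CC1=C(/C=C/C(C)=C/C=O)C(C)(C)C[C@H](O[Si](C)(C)C(C)(C)C)C1
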